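## Structural features

The target is a dibenzylbutyrolactone. It has one γ-lactone ring (O1, carbonyl C2, C3, C4, C5) and two benzene rings attached through single methylene carbons: C6 joins C3 to ring A (3-hydroxy-4,5-dimethoxyphenyl) and C7 joins C4 to ring B (3,4-dimethoxyphenyl). C3 and C4 are adjacent stereocentres, both R, so the two arylmethyl groups are trans on the ring. C3 is α to the lactone carbonyl, so its configuration can be corrected by equilibration to the more stable trans isomer. C4 has no activating group in the lactone and must be set absolutely. The fragile features are the free phenol of ring A (acidic, oxidisable as phenoxide), the lactone (opened by hydroxide or alkoxide), the benzylic positions, and the two oxygen-rich arenes; ring A in particular can trap a cation at C5 in a six-membered cyclisation. The skeleton is easy; the real difficulty is the absolute configuration at C4, a CH carrying three sp3 carbon substituents of similar size (C3, C5, C7) with no handle nearby. The key step exploits the fact that C5, the lactone CH2–O carbon, can be carried as a formyl group in an open chain. The formyl group makes C4–H enolisable so that the C4 epimers interconvert, and its reduction forms the C5–H bond and switches that lability off. Because C3 stays epimerisable to the end, the precursor needs no defined stereocentre.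

## Logic of the disconnections

**15 ⇒ 13 (through 14).** The O1–C2 bond is cut and the configuration at C3 is left open. The lactone C3–H is the only acidic C–H in 14 and the trans isomer is favoured, so C3 can be set last under thermodynamic control. The gain is that only C4 needs absolute control. The forward step must close the ring and equilibrate C3 without touching C4 and without harming the phenol.

**13 ⇒ 12.** The C5–H bond is cut, returning C5 to a formyl group. With C5 as an aldehyde, C4 becomes enolisable, so its configuration is selected rather than made. The gain is a precursor with no defined stereocentre. The forward step needs a reductant that accepts only one C4 configuration whatever C3 is, that leaves the ester alone, and that is slower on the mismatched aldehyde than racemisation at C4.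

**12 ⇒ 11.** No skeletal bond is cut. C5 is masked as a dimethyl acetal and the phenol as a tetrahydropyranyl ether. The carbanion chemistry that builds the chain tolerates neither a free aldehyde nor a free phenol, and both masks are acetals that fall in one mild aqueous acid step. The forward step must be mild enough that the liberated aldehyde does not attack ring A.

**11 ⇒ 9 + 4.** The C3–C6 bond is cut. C3 is α to the ester and is the natural nucleophile; C6 as a primary benzylic bromide has no β-hydrogen and cannot eliminate. The molecule is split into the ring-A unit and a C4-branched ester. The forward step needs clean enolate formation without self-condensation; no stereocontrol is asked for.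

**9 ⇒ 6 + 7 (7 from 5).** The C4–C7 bond is cut. C4 is the β-carbon of 6, which already holds C2 as ester and C5 as acetal, so the two ends never need to be told apart. The C3–C4 bond is therefore never made. Forming it from an aldehyde enamine and a secondary α-bromo ester was weighed and discarded, because such a halide tends to eliminate to the cinnamate or alkylate nitrogen. The forward step needs 1,4- over 1,2-addition and a benzylic organomagnesium reagent formed without homocoupling.

**4 ⇒ 3 ⇒ 2 ⇒ 1.** Only functional groups change: C6–Br from C6–OH from the formyl group, and the phenol is protected first. This ties ring A to a commercial aldehyde. The bromination must be neutral so that the acid-labile ether survives.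

## Other disconnections considered

**Alternative 1:** The cut runs through C4–C5 and O1–C2, so the lactone ring is built last.
- **Forward key step:** (2R)-2-[3-(benzyloxy)-4,5-dimethoxybenzyl]-4-(3,4-dimethoxyphenyl)-4-oxobutanoic acid A1 has C3 already set and C7 as a ketone. It would be hydroxymethylated at C4 with formalin and hydroxide (aldol addition of the ketone enolate). On acidification the new alcohol would close onto the carboxyl group to give the trans keto lactone A2, C4 having equilibrated through the ketone enolate. Hydrogenolysis over Pd/C in acid would then remove the benzylic carbonyl oxygen and the benzyl ether together and give 15.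
- **In its favour:** the ring and the trans relationship arise in one classical operation, and no enzyme has to be found, so it is the better plan on predictability.
- **Against it here:**
  - The absolute configuration must be bought earlier, for example by hydrogenating a Stobbe-type alkylidene succinate half-ester with [Rh(cod)2]BF4 and a chiral bisphosphine.
  - The aryl ketone must be installed by acylating the ring-B arene with a donor whose own ring A can compete intramolecularly.
  - A1 has two hydrogens at C4, so a second hydroxymethylation can compete.
  - In A2 both C3 and C4 are enolisable, so prolonged base after ring closure could erode the absolute configuration.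
- **Comparison:** on structure the two plans use the same trans preference in mirror fashion (here C3 fixed and C4 equilibrated), which is equal in principle. The chosen plan is safer in that only one centre is ever acidic after its key step. On step economy the two should be about equal, roughly eight steps from 1.

**Alternative 2:** The cuts are C7–aryl and C3–C6.
- **Forward key step:** ethyl (1S,5R)-2-oxo-3-oxabicyclo[3.1.0]hexane-1-carboxylate A3 is a chiral-pool cyclopropane lactone in which C4 is already configured and C7 is the cyclopropane methylene. A ring-B arylmagnesium bromide with catalytic CuI would open the ring at that CH2 in an SN2-type homoconjugate addition. The resulting stabilised enolate would be benzylated in the same flask by a ring-A benzylic bromide to give A4. Dealkoxycarbonylation (LiCl, wet DMSO, heat) would give the benzyl ether A5 with C3 settling trans, and hydrogenolysis would give 15.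
- **In its favour:** C4 comes from a cheap chiral-pool unit and is never touched. Ring B enters as a simple aryl Grignard reagent, which is more dependable than the benzylic one of step 4. Both arenes are attached in one pot. The longest line should be about six steps, so this alternative is better on step economy and at least equal on predictability.
- **Against it here:**
  - A quaternary centre is formed by benzylating a hindered, doubly stabilised enolate.
  - The decarboxylation needs high temperature.
  - The ring-A bromide still costs three steps.
  - The enantiomeric purity of the product cannot exceed that of A3.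
- **Comparison:** C3 again rests on the trans preference after decarboxylation, which is equal to the chosen plan. The chosen plan keeps a catalytic source of chirality, needs no stereodefined building block, and runs its stereo-determining step in water on the free phenol.

**Alternative 3:** The cut is C3–C4.
- **Forward key step:** (2R,3E)-5-(3,4-dimethoxyphenyl)pent-3-en-2-yl 3-[3-(benzyloxy)-4,5-dimethoxyphenyl]propanoate A6 would be converted (LiN(i-Pr)2, THF/DMPU, Me3SiCl) into its (Z)-silyl ketene acetal. This rearranges through a chair with the carbinol methyl and both arylmethyl groups equatorial, giving (2R,3S,4E)-2-[3-(benzyloxy)-4,5-dimethoxybenzyl]-3-(3,4-dimethoxybenzyl)hex-4-enoic acid A7. Cleavage of the propenyl group (OsO4/NaIO4), borohydride reduction and lactonisation would give A5, and hydrogenolysis would give 15.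
- **In its favour:** one stereospecific pericyclic step forms the central bond and both centres from a single carbinol centre. C4 is fixed by chair chirality transfer and not by screening, which is the better point on mechanism. A leak in ketene acetal geometry affects only C3, which the lactone can still correct; on that point it is equal to the chosen plan.
- **Against it here:**
  - The enantiopure (E)-allylic alcohol and the ring-A propanoic acid must each be made in several steps.
  - A boat pathway would damage C4 irreversibly.
  - The alkene cleavage must spare two electron-rich arenes.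
  - The aldehyde formed on cleavage has exactly the C4 lability that the chosen plan exploits, here as a liability.
- **Comparison:** the route should run to eleven or more steps, clearly worse on step economy.

Key step: step 7

Remark: the target SMILES corresponds to the trans-(3R,4R) lactone. The carbinol-bearing carbon of 13, and the formyl-bearing carbon of the aldehyde the enzyme must accept, have the same spatial arrangement and are also R. The descriptors of A2, A4 and A7 were checked against this and needed no correction.

Remark: C4 of 12 is a dialkyl-substituted, not a benzylic, α-carbon. Its racemisation at neutral pH cannot be taken for granted, so step 7 provides for it.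

Remark: 5 and 6 are taken as purchased, and the ketoreductase is chosen from a commercial panel by screening. Compounds 9, 11 and 12 are stereorandom on purpose.

## Route

Step 1
Reactants: 1 3-hydroxy-4,5-dimethoxybenzaldehyde
Product: 2 3,4-dimethoxy-5-[(tetrahydro-2H-pyran-2-yl)oxy]benzaldehyde (racemic at the acetal carbon)
Conditions: 3,4-dihydro-2H-pyran, PPTS (cat.), CH2Cl2, 20 °C
Reagents that add atoms: 3,4-dihydro-2H-pyran, C1=COCCC1
Why: Acid-catalysed addition of the phenol to the enol ether (tetrahydropyranylation) gives a mixed acetal that is inert to hydride, strong base and neutral bromination and falls in the same mild acid step that later unmasks C5. The new acetal centre is racemic and disappears again in step 6.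

Step 2
Reactants: 2 3,4-dimethoxy-5-[(tetrahydro-2H-pyran-2-yl)oxy]benzaldehyde
Product: 3 {3,4-dimethoxy-5-[(tetrahydro-2H-pyran-2-yl)oxy]phenyl}methanol
Conditions: NaBH4, MeOH, 0 °C
Reagents that add atoms: none
Why: Borohydride reduction of an aromatic aldehyde; the acetal and the aryl ethers do not react.

Step 3
Reactants: 3 {3,4-dimethoxy-5-[(tetrahydro-2H-pyran-2-yl)oxy]phenyl}methanol
Product: 4 2-[5-(bromomethyl)-2,3-dimethoxyphenoxy]tetrahydro-2H-pyran
Conditions: PPh3, CBr4, CH2Cl2, 0 °C
Reagents that add atoms: carbon tetrabromide, BrC(Br)(Br)Br
Why: Appel bromination runs through an alkoxyphosphonium ion and bromide displacement without free acid, so the acid-labile tetrahydropyranyl ether should survive. The electron-rich benzylic bromide is used at once without storage.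

Step 4
Reactants: 5 3,4-dimethoxybenzyl chloride; 6 methyl (E)-4,4-dimethoxybut-2-enoate
Product: 9 methyl 3-(3,4-dimethoxybenzyl)-4,4-dimethoxybutanoate (racemic), via 3,4-dimethoxybenzylmagnesium chloride 7 (not isolated), via trimethylsilyl ketene acetal 8 (not isolated)
Conditions: Mg, THF, 0 °C; then 6, CuBr·SMe2 (10 mol%), Me3SiCl, THF, −78 → −30 °C; sat. aq. NH4Cl
Reagents that add atoms: none
Why: Copper-catalysed, chlorosilane-accelerated conjugate addition of a Grignard reagent to an enoate: the benzyl group is delivered to the β-carbon (C4) and the enolate is trapped as 8, which suppresses 1,2-addition and condensation. Mild aqueous work-up returns the ester and leaves the dimethyl acetal intact. C4 is formed racemic, as the plan requires.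

Step 5
Reactants: 9 methyl 3-(3,4-dimethoxybenzyl)-4,4-dimethoxybutanoate; 4 2-[5-(bromomethyl)-2,3-dimethoxyphenoxy]tetrahydro-2H-pyran
Product: 11 methyl 2-{3,4-dimethoxy-5-[(tetrahydro-2H-pyran-2-yl)oxy]benzyl}-3-(3,4-dimethoxybenzyl)-4,4-dimethoxybutanoate (all stereoisomers), via lithium enolate 10 (not isolated)
Conditions: LiN(i-Pr)2 (LDA), THF, −78 °C; then 4, DMPU, −78 → −20 °C
Reagents that add atoms: none
Why: Alkylation of a lithium ester enolate with a primary benzylic bromide that has no β-hydrogen; the acetal oxygens sit on C5, not on C4, so the enolate cannot expel them. The diastereomers formed at C3 are all wanted.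

Step 6
Reactants: 11 methyl 2-{3,4-dimethoxy-5-[(tetrahydro-2H-pyran-2-yl)oxy]benzyl}-3-(3,4-dimethoxybenzyl)-4,4-dimethoxybutanoate
Product: 12 methyl 2-(3-hydroxy-4,5-dimethoxybenzyl)-4-(3,4-dimethoxyphenyl)-3-formylbutanoate (all four stereoisomers)
Conditions: 1 M aq. HCl, THF, 20 °C
Reagents that add atoms: water, O
Why: Specific-acid hydrolysis of two acetals: the dimethyl acetal gives the aldehyde (its oxygen comes from water) and the aryl tetrahydropyranyl ether gives the phenol, while the methyl ester stays. Dilute acid in a water-rich medium at room temperature keeps the oxocarbenium ion from attacking ring A; the aldehyde is used promptly.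

Step 7
Reactants: 12 methyl 2-(3-hydroxy-4,5-dimethoxybenzyl)-4-(3,4-dimethoxyphenyl)-3-formylbutanoate (all four stereoisomers)
Product: 13 methyl (3R)-2-(3-hydroxy-4,5-dimethoxybenzyl)-4-(3,4-dimethoxyphenyl)-3-(hydroxymethyl)butanoate (both epimers at C2 of the butanoate)
Conditions: ketoreductase (screened; accepts the (4R)-aldehyde only), NADP+ (cat.), glucose dehydrogenase, D-glucose, KH2PO4/K2HPO4 buffer (0.2 M, pH 8.0–8.5), DMSO (10% v/v), 30–35 °C, low enzyme loading, 24–48 h
Reagents that add atoms: none
Why: The ketoreductase binds 12 and NADPH and transfers hydride to the formyl carbon C5, forming the new C5–H bond, while glucose dehydrogenase and D-glucose return NADP+ to NADPH and drive the reduction to completion. The closest known reaction type is the alcohol-dehydrogenase dynamic reductive kinetic resolution of racemic α-branched aldehydes such as 2-arylpropanals and 3-substituted 4-oxobutanoates. No ring is closed and no skeletal bond is formed. The new stereocentre is C4, which is not created by the hydride transfer but selected: the chiral active site accepts only the aldehyde whose C4 has the (4R) arrangement, so the enzyme is the controlling element. The mismatched (4S) aldehyde returns to the (4R) form through the enol or enolate of the formyl group. Because this α-carbon is dialkyl-substituted and not benzylic, that exchange is helped by the mildly basic, concentrated phosphate buffer (general base catalysis) and the warm temperature, and the enzyme loading is kept low so that reduction of the mismatched aldehyde never competes with its racemisation. Reduction removes the carbonyl that acidifies C4, so the configuration is locked in 13. The step needs chemoselectivity for the aldehyde over the methyl ester (inherent in the enzyme class), recognition at C4 that ignores C3 (sought by screening; C3 lies one atom further from the carbonyl), and enolisation at C4 far faster than at the ester-activated C3 (secured by the greater acidity of an aldehyde α-hydrogen); any 13 that lactonises in the buffer is harmless because step 8 closes the ring anyway.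

Step 8
Reactants: 13 methyl (3R)-2-(3-hydroxy-4,5-dimethoxybenzyl)-4-(3,4-dimethoxyphenyl)-3-(hydroxymethyl)butanoate
Product: 15 (3R,4R)-3-(3-hydroxy-4,5-dimethoxybenzyl)-4-(3,4-dimethoxybenzyl)dihydrofuran-2(3H)-one (target), via C3-epimeric (4R)-lactone mixture 14 (not isolated)
Conditions: p-TsOH·H2O (5 mol%), toluene, 40 °C; then DBU (3 equiv), 80 °C, Ar; aq. citric acid
Reagents that add atoms: none
Why: Acid-catalysed intramolecular transesterification (5-exo-trig) closes the γ-lactone with loss of methanol. DBU then equilibrates C3 through the lactone enolate to the thermodynamically preferred trans isomer, while C4 no longer carries an acidic hydrogen and keeps its configuration. The phenol is only deprotonated reversibly and returns on acidic work-up.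

## Compound list

1 | 3-hydroxy-4,5-dimethoxybenzaldehyde | COc1cc(C=O)cc(O)c1OC | starting material
2 | 3,4-dimethoxy-5-[(tetrahydro-2H-pyran-2-yl)oxy]benzaldehyde (racemic) | COc1cc(C=O)cc(OC2CCCCO2)c1OC | intermediate
3 | {3,4-dimethoxy-5-[(tetrahydro-2H-pyran-2-yl)oxy]phenyl}methanol (racemic) | COc1cc(CO)cc(OC2CCCCO2)c1OC | intermediate
4 | 2-[5-(bromomethyl)-2,3-dimethoxyphenoxy]tetrahydro-2H-pyran (racemic) | COc1cc(CBr)cc(OC2CCCCO2)c1OC | intermediate
5 | 3,4-dimethoxybenzyl chloride | COc1ccc(CCl)cc1OC | starting material
6 | methyl (E)-4,4-dimethoxybut-2-enoate | COC(=O)/C=C/C(OC)OC | starting material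
7 | (3,4-dimethoxybenzyl)magnesium chloride | COc1ccc(C[Mg]Cl)cc1OC | intermediate
8 | {[3-(3,4-dimethoxybenzyl)-1,4,4-trimethoxybut-1-en-1-yl]oxy}trimethylsilane (alkene geometry not defined, racemic) | COC(O[Si](C)(C)C)=CC(Cc1ccc(OC)c(OC)c1)C(OC)OC | intermediate
9 | methyl 3-(3,4-dimethoxybenzyl)-4,4-dimethoxybutanoate (racemic) | COC(=O)CC(Cc1ccc(OC)c(OC)c1)C(OC)OC | intermediate
10 | lithium enolate of 9 | COC(O[Li])=CC(Cc1ccc(OC)c(OC)c1)C(OC)OC | intermediate
11 | methyl 2-{3,4-dimethoxy-5-[(tetrahydro-2H-pyran-2-yl)oxy]benzyl}-3-(3,4-dimethoxybenzyl)-4,4-dimethoxybutanoate (all stereoisomers) | COC(=O)C(Cc1cc(OC2CCCCO2)c(OC)c(OC)c1)C(Cc1ccc(OC)c(OC)c1)C(OC)OC | intermediate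
12 | methyl 2-(3-hydroxy-4,5-dimethoxybenzyl)-4-(3,4-dimethoxyphenyl)-3-formylbutanoate (all four stereoisomers) | COC(=O)C(Cc1cc(O)c(OC)c(OC)c1)C(C=O)Cc1ccc(OC)c(OC)c1 | intermediate
13 | methyl (3R)-2-(3-hydroxy-4,5-dimethoxybenzyl)-4-(3,4-dimethoxyphenyl)-3-(hydroxymethyl)butanoate (both C2 epimers) | COC(=O)C(Cc1cc(O)c(OC)c(OC)c1)[C@H](CO)Cc1ccc(OC)c(OC)c1 | intermediate
14 | (4R)-3-(3-hydroxy-4,5-dimethoxybenzyl)-4-(3,4-dimethoxybenzyl)dihydrofuran-2(3H)-one (both C3 epimers) | COc1ccc(C[C@H]2COC(=O)C2Cc2cc(O)c(OC)c(OC)c2)cc1OC | intermediate
15 | (3R,4R)-3-(3-hydroxy-4,5-dimethoxybenzyl)-4-(3,4-dimethoxybenzyl)dihydrofuran-2(3H)-one | COc1ccc(C[C@H]2COC(=O)[C@@H]2Cc2cc(O)c(OC)c(OC)c2)cc1OC | target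

## Step count and least certain steps

Total step count: 8.

Longest linear sequence: 7 steps (1 → 2 → 3 → 4 → 11 → 12 → 13 → 15, that is steps 1, 2, 3, 5, 6, 7, 8). The branch 5 + 6 → 9 is one step and joins at step 5.

**Step 7 (key step).** The most likely failure is that racemisation at C4 falls behind hydride transfer. C4–H is activated only by the formyl group and lacks the benzylic assistance of the usual substrates, so the process could decay into a simple kinetic resolution. To a lesser degree, selectivity could erode for one of the two C3 series. Fallback: the enzymatic reduction is run deliberately as a kinetic resolution of 12 to about half conversion. Product 13 is separated from the unreduced aldehyde, methyl (3S)-2-(3-hydroxy-4,5-dimethoxybenzyl)-4-(3,4-dimethoxyphenyl)-3-formylbutanoate F1. F1 is racemised at the formyl-bearing carbon in a separate flask (catalytic DBU or pyrrolidinium acetate, toluene, 40 °C) and returned as 12 to the next cycle. Racemisation and reduction are thus decoupled. The fallback sets out from 12 and comes back to the route at 13.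

**Step 4.** Two things could go wrong: homocoupling during formation of the electron-rich benzylic Grignard reagent, and sluggish benzyl transfer from copper that lets 1,2-addition to the ester compete. Fallback with a stabilised benzyl anion equivalent: 3,4-dimethoxybenzaldehyde and propane-1,3-dithiol (BF3·OEt2, CH2Cl2) give 2-(3,4-dimethoxyphenyl)-1,3-dithiane F2. Deprotonation with n-BuLi (THF, DMPU, −78 °C) and conjugate addition to 6 give methyl 3-[2-(3,4-dimethoxyphenyl)-1,3-dithian-2-yl]-4,4-dimethoxybutanoate F3. Desulfurisation with Raney Ni in ethanol gives 9. The fallback sets out from 6 and comes back at 9.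

**Step 5.** Alkylation of the β-branched enolate could be slow, allowing proton exchange with the product and self-condensation, and the labile benzylic bromide could ionise and decompose. Fallback by aldol condensation and hydrogenation, which also makes steps 2 and 3 unnecessary:
- The lithium enolate of 9 is added to aldehyde 2 (THF, −78 °C) to give methyl 2-{[3,4-dimethoxy-5-(tetrahydro-2H-pyran-2-yloxy)phenyl](hydroxy)methyl}-3-(3,4-dimethoxybenzyl)-4,4-dimethoxybutanoate F4.
- Mesylation (MsCl, Et3N) gives methyl 2-{[3,4-dimethoxy-5-(tetrahydro-2H-pyran-2-yloxy)phenyl][(methylsulfonyl)oxy]methyl}-3-(3,4-dimethoxybenzyl)-4,4-dimethoxybutanoate F5.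
- Elimination with DBU gives methyl 2-[3,4-dimethoxy-5-(tetrahydro-2H-pyran-2-yloxy)benzylidene]-3-(3,4-dimethoxybenzyl)-4,4-dimethoxybutanoate F6.
- Hydrogenation of the alkene (H2, Pd/C, EtOAc) gives 11.

The fallback sets out from 9 and 2 and comes back at 11.

**Step 6.** Acid could promote attack of the liberated aldehyde or its oxocarbenium ion on ring A (six-membered cyclisation), and aldol-type self-condensation, before both acetals are cleaved. Fallback by staged unmasking that keeps the aldehyde away from mineral acid: PPTS in methanol at 20 °C removes only the tetrahydropyranyl group, because the dimethyl acetal merely exchanges with the solvent. This gives methyl 2-(3-hydroxy-4,5-dimethoxybenzyl)-3-(3,4-dimethoxybenzyl)-4,4-dimethoxybutanoate F7. The aldehyde is then released under near-neutral conditions (LiBF4, wet MeCN, 20 °C) just before the enzymatic step. The fallback sets out from 11 and comes back at 12.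

## Further compounds

F1 | step 7 | methyl (3S)-2-(3-hydroxy-4,5-dimethoxybenzyl)-4-(3,4-dimethoxyphenyl)-3-formylbutanoate (both C2 epimers) | COC(=O)C(Cc1cc(O)c(OC)c(OC)c1)[C@@H](C=O)Cc1ccc(OC)c(OC)c1
F2 | step 4 | 2-(3,4-dimethoxyphenyl)-1,3-dithiane | COc1ccc(C2SCCCS2)cc1OC
F3 | step 4 | methyl 3-[2-(3,4-dimethoxyphenyl)-1,3-dithian-2-yl]-4,4-dimethoxybutanoate (racemic) | COC(=O)CC(C(OC)OC)C1(c2ccc(OC)c(OC)c2)SCCCS1
F4 | step 5 | methyl 2-{[3,4-dimethoxy-5-(tetrahydro-2H-pyran-2-yloxy)phenyl](hydroxy)methyl}-3-(3,4-dimethoxybenzyl)-4,4-dimethoxybutanoate (all stereoisomers) | COC(=O)C(C(O)c1cc(OC2CCCCO2)c(OC)c(OC)c1)C(Cc1ccc(OC)c(OC)c1)C(OC)OC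
F5 | step 5 | methyl 2-{[3,4-dimethoxy-5-(tetrahydro-2H-pyran-2-yloxy)phenyl][(methylsulfonyl)oxy]methyl}-3-(3,4-dimethoxybenzyl)-4,4-dimethoxybutanoate (all stereoisomers) | COC(=O)C(C(OS(C)(=O)=O)c1cc(OC2CCCCO2)c(OC)c(OC)c1)C(Cc1ccc(OC)c(OC)c1)C(OC)OC
F6 | step 5 | methyl 2-[3,4-dimethoxy-5-(tetrahydro-2H-pyran-2-yloxy)benzylidene]-3-(3,4-dimethoxybenzyl)-4,4-dimethoxybutanoate (alkene geometry not defined, all stereoisomers) | COC(=O)C(=Cc1cc(OC2CCCCO2)c(OC)c(OC)c1)C(Cc1ccc(OC)c(OC)c1)C(OC)OC
F7 | step 6 | methyl 2-(3-hydroxy-4,5-dimethoxybenzyl)-3-(3,4-dimethoxybenzyl)-4,4-dimethoxybutanoate (all four stereoisomers) | COC(=O)C(Cc1cc(O)c(OC)c(OC)c1)C(Cc1ccc(OC)c(OC)c1)C(OC)OC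
A1 | alternative 1 | (2R)-2-[3-(benzyloxy)-4,5-dimethoxybenzyl]-4-(3,4-dimethoxyphenyl)-4-oxobutanoic acid | OC(=O)[C@@H](CC(=O)c1ccc(OC)c(OC)c1)Cc1cc(OCc2ccccc2)c(OC)c(OC)c1
A2 | alternative 1 | (3R,4R)-3-[3-(benzyloxy)-4,5-dimethoxybenzyl]-4-(3,4-dimethoxybenzoyl)dihydrofuran-2(3H)-one | COc1ccc(C(=O)[C@H]2COC(=O)[C@@H]2Cc2cc(OCc3ccccc3)c(OC)c(OC)c2)cc1OC
A3 | alternative 2 | ethyl (1S,5R)-2-oxo-3-oxabicyclo[3.1.0]hexane-1-carboxylate | C1[C@H]2COC(=O)[C@]21C(=O)OCC
A4 | alternative 2 | ethyl (3R,4R)-3-[3-(benzyloxy)-4,5-dimethoxybenzyl]-4-(3,4-dimethoxybenzyl)-2-oxotetrahydrofuran-3-carboxylate (arylmethyl groups trans) | COc1ccc(C[C@H]2COC(=O)[C@]2(C(=O)OCC)Cc2cc(OCc3ccccc3)c(OC)c(OC)c2)cc1OC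
A5 | alternative 2 | (3R,4R)-3-[3-(benzyloxy)-4,5-dimethoxybenzyl]-4-(3,4-dimethoxybenzyl)dihydrofuran-2(3H)-one | COc1ccc(C[C@H]2COC(=O)[C@@H]2Cc2cc(OCc3ccccc3)c(OC)c(OC)c2)cc1OC
A6 | alternative 3 | (2R,3E)-5-(3,4-dimethoxyphenyl)pent-3-en-2-yl 3-[3-(benzyloxy)-4,5-dimethoxyphenyl]propanoate | C[C@@H](OC(=O)CCc1cc(OCc2ccccc2)c(OC)c(OC)c1)/C=C/Cc1ccc(OC)c(OC)c1
A7 | alternative 3 | (2R,3S,4E)-2-[3-(benzyloxy)-4,5-dimethoxybenzyl]-3-(3,4-dimethoxybenzyl)hex-4-enoic acid | COc1ccc(C[C@@H](/C=C/C)[C@@H](Cc2cc(OCc3ccccc3)c(OC)c(OC)c2)C(=O)O)cc1OC
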